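You asked for a quick number, but rate constants are more than I can offer; the runs give two working figures instead.

| flask | substrate | reagent | remark | time |
|---|---|---|---|---|
| green | 20 mM | 60 mM | run made earlier |  |
| red | 20 mM | 40 mM | run made earlier |  |
| amber | 20 mM | 90 mM | run made earlier |  |
| theta | 20 mM | 60.0 mM | everything together at the start | 15 d |
| zeta | 20 mM (fed, over 10 d) | 60.0 mM | all else is in the flask from the start; the feed brings no volume worth counting | 15 d |
| delta | 20 mM | 60.0 mM (fed, over 10 d) | all else is in the flask from the start; the feed brings no volume worth counting | 15 d |

| run | time / d | target / % |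
|---|---|---|
| green | 4.00 | 19.3 |
| green | 8.00 | 17.7 |
| green | 12.0 | 15.0 |
| green | 15.0 | 13.9 |
| red | 2.50 | 15.8 |
| red | 6.00 | 14.5 |
| red | 12.0 | 13.1 |
| red | 20.0 | 11.4 |
| amber | 1.25 | 28.5 |
| amber | 3.00 | 24.7 |
| amber | 8.00 | 19.0 |
| amber | 20.0 | 10.8 |

(readings scatter by 0.3 percentage points)

1. the best flask by amount of target, in percent of the substrate charged; "all alike" if 1.5 percentage points covers them all (theta / zeta / delta / all alike)
2. amount of target at the end, in percent of the substrate charged, theta
3. amount of target at the end, in percent of the substrate charged, zeta
4. amount of target at the end, in percent of the substrate charged, delta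

- a reading or a percentage of target counts all its forms, free or not

Target is already falling after the first amber reading, 28.5% at 1.25 d, so I take that time as a generous lifetime of substrate. The slow feed of 10 d then spans 8.00 such turnovers. Reagent seen, the c(reagent) fed during one substrate lifetime, is therefore 7.50 mM in delta. The first red reading gives the yield per mM of reagent, 0.00395 /mM as a fraction of the substrate charged.

Because the substrate lifetime is much shorter than the feed, I reckon delta at 2.96%. Theta has the green charge, so I read 13.9% from the green run at 15 d. For zeta I have no figure of my own, only the expectation that it lands above theta.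

Your forecast names zeta as best, with 14% for theta, 16.8% for zeta and 15.5% for delta, the last on the supposition that “the partition is a reversible equilibrium”. We part on delta, where my number is lower.

The flasks give 13.8% in theta, 19.4% in zeta and 1.56% in delta, so zeta is best.

    substrate → side product A (k = 1.30 × 10⁻⁵ /s)
    substrate + reagent → target (k = 1.50 × 10⁻⁴ /M/s)
    2 substrate → side product B (k = 2.80 × 10⁻⁴ /M/s)
    reagent + target → over-reaction product (k = 1.00 × 10⁻⁵ /M/s)
    target ⇌ isomer of the product (K = 0.440, k = 6.10 × 10⁻⁶ /s)
    crystals ⇌ target, rate k6*(cs6 - [target]) while solid is left; crystals form when [target] > cs6 (solubility = 8.70 mM, k = 1.40 × 10⁻⁴ /s)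

In delta, one half-life of substrate to side product A, 0.617 d, admits 3.70 mM of reagent. At that level the pseudo-first-order rate of substrate + reagent to target is 5.55 × 10⁻⁷ /s, far below the 1.3 × 10⁻⁵ /s of the turning to side product A. Reagent seen gave 2.96% for delta, which holds 1.56%. In the neighbour of zeta charged with 15 mM of reagent, the same yield per mM gives 5.92%, and that flask holds 8.33%.

(The numbers in the tables were computed from invented constants.)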